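## Retrosynthetic overview

- **Structural feature:** the strategy rests on the open chain C1–C4. The threo (non-meso) CH(CH3)–CH(CH3) pair C2/C3 lies between the diarylmethine carbon C1 and the benzylic C4H2. Without the phloroglucinol ring, this chain is a twofold-symmetric 1,4-diaryl-2,3-dimethylbutane.
- **Late disconnections:** first the acyl–aryl bond on the phloroglucinol ring (Hoesch acylation, which also brings in the only OCH3 of the target). Then the C1–phloroglucinol bond (p-methoxybenzyl cation plus 1,3,5-trimethoxybenzene, with C1 set by 1,2-induction from C2).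
- **Key disconnection:** both CH2–aryl bonds at once, leading back to the bis(N-hydroxyphthalimide) ester of (3S,4S)-3,4-dimethyladipic acid and an arylzinc reagent.
- **Origin of the diacid:** it is ring-opened trans-4,5-dimethylcyclohexene. Ring C4/C5 become chain C2/C3, the allylic ring CH2 groups become chain C1/C4, and the alkene carbons are later lost as CO2. The alkene comes from (1S,2S)-cyclohex-4-ene-1,2-dicarboxylic acid.
- **Rings:** no ring is formed in the route. All four benzene rings are bought, and the only carbocycle handled is cleaved.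

Key step: step 7

Remark 1: acid 1 is taken as purchasable in resolved form; otherwise the racemic trans-diacid is resolved through a salt with a chiral amine. Chain atoms are called C1 (diarylmethine), C2, C3 and C4 (benzylic CH2) throughout.

Remark 2: oxidation at C1 and capture by the arene are run as two separate operations. DDQ would also engage the equally electron-rich 1,3,5-trimethoxybenzene and the more easily oxidised diarylmethine product.

## Route

**Step 1**
Reactants: 1 (1S,2S)-cyclohex-4-ene-1,2-dicarboxylic acid
Product: 2 [(1S,2S)-cyclohex-4-ene-1,2-diyl]dimethanol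
Conditions: LiAlH4 (3 equiv), THF, 0 °C → reflux; aqueous NaOH work-up
Reagents that add atoms: none
Why: Hydride reduction of both carboxyl groups by LiAlH4 is the standard acid-to-alcohol reduction and leaves the isolated alkene and the two ring stereocentres untouched.

**Step 2**
Reactants: 2 [(1S,2S)-cyclohex-4-ene-1,2-diyl]dimethanol
Product: 3 [(1S,2S)-cyclohex-4-ene-1,2-diyl]bis(methylene) bis(4-methylbenzenesulfonate)
Conditions: TsCl (2.4 equiv), pyridine, 0 °C
Reagents that add atoms: 4-methylbenzenesulfonyl chloride, Cc1ccc(cc1)S(=O)(=O)Cl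
Why: Tosylation of two unhindered primary alcohols takes place at oxygen only, so no stereocentre is involved.

**Step 3**
Reactants: 3 [(1S,2S)-cyclohex-4-ene-1,2-diyl]bis(methylene) bis(4-methylbenzenesulfonate)
Product: 4 (4S,5S)-4,5-dimethylcyclohexene
Conditions: LiAlH4 (3 equiv), THF, reflux; aqueous work-up; fractional distillation (volatile hydrocarbon)
Reagents that add atoms: none
Why: SN2 displacement of primary tosylates by hydride (sulfonate deoxygenation) turns both CH2OTs groups into CH3 at carbons outside the stereocentres and does not affect the alkene.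

**Step 4**
Reactants: 4 (4S,5S)-4,5-dimethylcyclohexene
Product: 6 (3S,4S)-3,4-dimethylhexanedioic acid, via secondary ozonide 5 (not isolated)
Conditions: O3, CH2Cl2, −78 °C, N2 purge; then 30 % H2O2, HCO2H, warm to 60 °C (CH2Cl2 distils off)
Reagents that add atoms: ozone, [O-][O+]=O; hydrogen peroxide, OO
Why: Ozonolysis (Criegee mechanism) cleaves the only C=C bond and the oxidative work-up takes the ozonide to the diacid, whose stereocentres lie β to the carboxyl groups and cannot enolise.

**Step 5**
Reactants: 6 (3S,4S)-3,4-dimethylhexanedioic acid; 7 N-hydroxyphthalimide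
Product: 8 bis(1,3-dioxoisoindolin-2-yl) (3S,4S)-3,4-dimethylhexanedioate
Conditions: 7 (2.2 equiv), N,N′-diisopropylcarbodiimide (2.2 equiv), DMAP (10 mol %), CH2Cl2, 0 °C → rt
Reagents that add atoms: none
Why: Carbodiimide (Steglich-type) esterification of two primary-alkyl carboxyl groups with an acidic N-hydroxy imide is the routine way to redox-active esters and does not touch C3/C4.

**Step 6**
Reactants: 9 4-bromoanisole
Product: 11 (4-methoxyphenyl)zinc chloride, via arylmagnesium bromide 10 (not isolated)
Conditions: Mg turnings, LiCl, THF, rt; then ZnCl2 (1.0 M in THF), 0 °C → rt; used as titrated solution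
Reagents that add atoms: magnesium, [Mg] (stays only in 10); zinc dichloride, Cl[Zn]Cl
Why: Grignard formation followed by transmetalation to zinc is the standard preparation of an arylzinc halide for Negishi coupling.

**Step 7**
Reactants: 8 bis(1,3-dioxoisoindolin-2-yl) (3S,4S)-3,4-dimethylhexanedioate; 11 (4-methoxyphenyl)zinc chloride
Product: 12 (2S,3S)-1,4-bis(4-methoxyphenyl)-2,3-dimethylbutane
Conditions: 11 (6 equiv), NiCl2·glyme (40 mol %), 4,4′-di-tert-butyl-2,2′-bipyridine (80 mol %), THF/DMF, rt, 12 h; dilute HCl work-up
Reagents that add atoms: none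
Why: The arylzinc reagent reduces and arylates the precatalyst to a monovalent arylnickel–bipyridine complex that passes one electron to a phthalimide ester; the radical anion breaks its N–O bond, loses CO2 and leaves a primary alkyl radical, which recombines with divalent arylnickel, and reductive elimination from trivalent nickel forms the CH2–aryl bond before the cycle runs again at the other terminus. The closest known reaction type is the nickel-catalysed decarboxylative Negishi arylation of redox-active esters of primary and secondary alkyl acids, used here twice on one molecule. No ring is closed and no stereocentre is made, because the radical carbons are the CH2 groups next to C2 and C3, so the methyl-bearing centres never become planar and keep the configuration bought with 1. The selectivity needed is chemoselectivity, namely capture of each radical by nickel ahead of hydrogen abstraction from solvent and ahead of carbonyl attack by the zinc reagent, which excess arylzinc, a catalyst loading counted per ester and the unhindered primary radical all serve. The substrate helps because its two termini are homotopic and lead to one final product, because no C–H bond stands in a 1,5-relation to either radical centre, and because the only plausible rearrangement of the mono-arylated radical, a 1,4-aryl shift through a spiro five-membered transition state, regenerates the same radical.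

**Step 8**
Reactants: 12 (2S,3S)-1,4-bis(4-methoxyphenyl)-2,3-dimethylbutane
Product: 13 (2R,3S)-1,4-bis(4-methoxyphenyl)-2,3-dimethylbutyl acetate (mixture of C1 epimers)
Conditions: DDQ (0.9 equiv), AcOH, 25–40 °C, dark; filtration; unreacted 12 recovered and recycled
Reagents that add atoms: acetic acid, CC(=O)O
Why: Benzylic C–H acetoxylation by quinone dehydrogenation abstracts hydride from a CH2 para to OCH3 and the solvent captures the cation; the two CH2 groups are homotopic so either gives 13, the acetoxy group slows a second abstraction at the same carbon, ring closure onto the distal arene is disfavoured because the attacking position would be meta to its OCH3, and the C1 epimer mixture does not matter since C1 is planarised again in step 9.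

**Step 9**
Reactants: 13 (2R,3S)-1,4-bis(4-methoxyphenyl)-2,3-dimethylbutyl acetate; 14 1,3,5-trimethoxybenzene
Product: 15 2-[(1S,2R,3S)-1,4-bis(4-methoxyphenyl)-2,3-dimethylbutyl]-1,3,5-trimethoxybenzene
Conditions: 14 (5 equiv), Bi(OTf)3 (5 mol %), CH2Cl2/MeNO2, −20 → 0 °C; chromatographic removal of the minor C1 epimer
Reagents that add atoms: none
Why: In this SN1-type Friedel–Crafts benzylation the p-methoxybenzyl cation should adopt the conformer in which the C2–H bond eclipses the C1–aryl bond (1,3-allylic strain), so CH3 and the branched C3 residue cover opposite faces and the arene enters past the small CH3, which corresponds to the S configuration at C1.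

**Step 10**
Reactants: 15 2-[(1S,2R,3S)-1,4-bis(4-methoxyphenyl)-2,3-dimethylbutyl]-1,3,5-trimethoxybenzene
Product: 16 2-[(1S,2R,3S)-1,4-bis(4-hydroxyphenyl)-2,3-dimethylbutyl]benzene-1,3,5-triol
Conditions: BBr3 (10 equiv), CH2Cl2, −78 → 0 °C; MeOH then H2O quench
Reagents that add atoms: none
Why: Lewis-acid cleavage of all five aryl methyl ethers by BBr3 is routine, and holding the temperature at or below 0 °C should keep the acid-sensitive C1–aryl bond, and with it the C1 configuration, intact.

**Step 11**
Reactants: 16 2-[(1S,2R,3S)-1,4-bis(4-hydroxyphenyl)-2,3-dimethylbutyl]benzene-1,3,5-triol; 17 3-(4-methoxyphenyl)propanenitrile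
Product: 19 1-{3-[(1S,2R,3S)-1,4-bis(4-hydroxyphenyl)-2,3-dimethylbutyl]-2,4,6-trihydroxyphenyl}-3-(4-methoxyphenyl)propan-1-one, via ketiminium chloride 18 (not isolated)
Conditions: 17 (1.2 equiv), ZnCl2 (0.5 equiv), dry HCl gas, Et2O/1,4-dioxane, 0 °C, 24 h; then H2O, 90 °C, 1 h
Reagents that add atoms: water, O; hydrogen chloride, Cl (stays only in 18)
Why: In the Hoesch acylation the activated nitrile attacks only the phloroglucinol ring, by far the most nucleophilic of the three phenolic rings; its two free CH positions are equivalent by rotation about the C1–aryl bond, the first acylation deactivates the ring against a second one and against protolytic loss of C1, and the OCH3 of the target arrives with 17 after the demethylation.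

## Compound list

| No. | Name | SMILES | Role |
|---|---|---|---|
| 1 | (1S,2S)-cyclohex-4-ene-1,2-dicarboxylic acid | OC(=O)[C@H]1CC=CC[C@@H]1C(=O)O | starting material |
| 2 | [(1S,2S)-cyclohex-4-ene-1,2-diyl]dimethanol | OC[C@H]1CC=CC[C@@H]1CO | intermediate |
| 3 | [(1S,2S)-cyclohex-4-ene-1,2-diyl]bis(methylene) bis(4-methylbenzenesulfonate) | Cc1ccc(cc1)S(=O)(=O)OC[C@H]1CC=CC[C@@H]1COS(=O)(=O)c1ccc(C)cc1 | intermediate |
| 4 | (4S,5S)-4,5-dimethylcyclohexene | C[C@H]1CC=CC[C@@H]1C | intermediate |
| 5 | (3S,4S)-3,4-dimethyl-7,8,9-trioxabicyclo[4.2.1]nonane (secondary ozonide, bridgeheads cis by ring constraint) | C[C@H]1C[C@H]2OO[C@@H](C[C@@H]1C)O2 | intermediate |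
| 6 | (3S,4S)-3,4-dimethylhexanedioic acid | OC(=O)C[C@H](C)[C@@H](C)CC(=O)O | intermediate |
| 7 | N-hydroxyphthalimide | ON1C(=O)c2ccccc2C1=O | starting material |
| 8 | bis(1,3-dioxoisoindolin-2-yl) (3S,4S)-3,4-dimethylhexanedioate | O=C(C[C@H](C)[C@@H](C)CC(=O)ON1C(=O)c2ccccc2C1=O)ON1C(=O)c2ccccc2C1=O | intermediate |
| 9 | 4-bromoanisole | COc1ccc(Br)cc1 | starting material |
| 10 | (4-methoxyphenyl)magnesium bromide | COc1ccc([Mg]Br)cc1 | intermediate |
| 11 | (4-methoxyphenyl)zinc chloride | COc1ccc([Zn]Cl)cc1 | intermediate |
| 12 | (2S,3S)-1,4-bis(4-methoxyphenyl)-2,3-dimethylbutane | COc1ccc(C[C@H](C)[C@@H](C)Cc2ccc(OC)cc2)cc1 | intermediate |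
| 13 | (2R,3S)-1,4-bis(4-methoxyphenyl)-2,3-dimethylbutyl acetate, C1 epimers | CC(=O)OC(c1ccc(OC)cc1)[C@H](C)[C@@H](C)Cc1ccc(OC)cc1 | intermediate |
| 14 | 1,3,5-trimethoxybenzene | COc1cc(OC)cc(OC)c1 | starting material |
| 15 | 2-[(1S,2R,3S)-1,4-bis(4-methoxyphenyl)-2,3-dimethylbutyl]-1,3,5-trimethoxybenzene | COc1cc(OC)c([C@H](c2ccc(OC)cc2)[C@H](C)[C@@H](C)Cc2ccc(OC)cc2)c(OC)c1 | intermediate |
| 16 | 2-[(1S,2R,3S)-1,4-bis(4-hydroxyphenyl)-2,3-dimethylbutyl]benzene-1,3,5-triol | Oc1cc(O)c([C@H](c2ccc(O)cc2)[C@H](C)[C@@H](C)Cc2ccc(O)cc2)c(O)c1 | intermediate |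
| 17 | 3-(4-methoxyphenyl)propanenitrile | COc1ccc(CCC#N)cc1 | starting material |
| 18 | ketiminium chloride of 19 | [Cl-].COc1ccc(CCC(=[NH2+])c2c(O)cc(O)c([C@H](c3ccc(O)cc3)[C@H](C)[C@@H](C)Cc3ccc(O)cc3)c2O)cc1 | intermediate |
| 19 | 1-{3-[(1S,2R,3S)-1,4-bis(4-hydroxyphenyl)-2,3-dimethylbutyl]-2,4,6-trihydroxyphenyl}-3-(4-methoxyphenyl)propan-1-one | COc1ccc(CCC(=O)c2c(O)cc(O)c([C@H](c3ccc(O)cc3)[C@H](C)[C@@H](C)Cc3ccc(O)cc3)c2O)cc1 | target |

Total step count: 11.
Longest linear sequence: 10 (steps 1–5 and 7–11; step 6 is a side branch).

## Steps most likely to fail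

**Step 8.** Hydride abstraction may continue at the second, equally reactive benzylic CH2. The β-branched cation may also lose the C2 proton before acetate capture, which would consume material through further oxidation and erase C2.

The fallback avoids the cation. It sets out from 12 and comes back at 15.
- Aerobic benzylic oxidation by hydrogen-atom abstraction (catalytic N-hydroxyphthalimide 7, Co(OAc)2, O2, MeCN, 60 °C, run to partial conversion) should give the stable (2R,3S)-1,4-bis(4-methoxyphenyl)-2,3-dimethylbutan-1-one F2. This ketone is easily separated from 12.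
- NaBH4 in MeOH at 0 °C then gives (2R,3S)-1,4-bis(4-methoxyphenyl)-2,3-dimethylbutan-1-ol F3 as a C1 epimer mixture.
- The alcohol is ionised with Bi(OTf)3 in the presence of 14, as in step 9, to reach 15.

**Step 9.** Facial selectivity may be poor, because the bias rests only on the size difference between CH3 and a sec-alkyl group. Reversible C–C bond formation or proton loss from the cation may erode the kinetic ratio.

The fallback replaces the cation by a neutral quinone methide, whose full exocyclic C=C bond sharpens the allylic-strain bias, and adds catalyst control. It sets out from 12 and comes back at 16.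
- BBr3 in CH2Cl2 gives 4,4′-[(2S,3S)-2,3-dimethylbutane-1,4-diyl]diphenol F4.
- DDQ (0.9 equiv) in MeOH dehydrogenates one p-alkylphenol terminus and methanol traps it as 4-[(2R,3S)-4-(4-hydroxyphenyl)-1-methoxy-2,3-dimethylbutyl]phenol F5.
- A chiral phosphoric acid is then used: 3,3′-bis(2,4,6-triisopropylphenyl)-1,1′-binaphthyl-2,2′-diyl hydrogen phosphate, in the enantiomer that matches the substrate bias. In toluene/CH2Cl2 it expels methanol to give 4-[(2R,3S)-4-(4-hydroxyphenyl)-2,3-dimethylbutylidene]cyclohexa-2,5-dien-1-one F6, which is not isolated.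
- The acid steers the 1,6-addition of 14 to give 4,4′-[(1S,2R,3S)-2,3-dimethyl-1-(2,4,6-trimethoxyphenyl)butane-1,4-diyl]diphenol F7.
- BBr3 then cleaves the three remaining methyl ethers to give 16.

**Step 7.** The coupling must succeed twice on one molecule. Hydrogen abstraction by the primary radical, radical dimerisation, or addition of the arylzinc reagent to an activated carbonyl at either terminus would divert material irreversibly.

The fallback separates decarboxylation from C–C bond formation. It sets out from 6 and comes back at 12.
- Hunsdiecker-type iododecarboxylation (PhI(OAc)2, I2, visible light, CH2Cl2, reflux) should give (2R,3R)-1,4-diiodo-2,3-dimethylbutane F1. The spatial arrangement is the same; the descriptors change only through the priority of CH2I.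
- F1 is arylated at both ends with Grignard reagent 10 under FeCl3/TMEDA catalysis in THF at 0 °C (Kumada-type coupling of primary alkyl halides).

## Further compounds

F1 | step 7 | (2R,3R)-1,4-diiodo-2,3-dimethylbutane | IC[C@H](C)[C@@H](C)CI
F2 | step 8 | (2R,3S)-1,4-bis(4-methoxyphenyl)-2,3-dimethylbutan-1-one | COc1ccc(cc1)C(=O)[C@H](C)[C@@H](C)Cc1ccc(OC)cc1
F3 | step 8 | (2R,3S)-1,4-bis(4-methoxyphenyl)-2,3-dimethylbutan-1-ol, C1 epimers | COc1ccc(cc1)C(O)[C@H](C)[C@@H](C)Cc1ccc(OC)cc1
F4 | step 9 | 4,4′-[(2S,3S)-2,3-dimethylbutane-1,4-diyl]diphenol | Oc1ccc(C[C@H](C)[C@@H](C)Cc2ccc(O)cc2)cc1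
F5 | step 9 | 4-[(2R,3S)-4-(4-hydroxyphenyl)-1-methoxy-2,3-dimethylbutyl]phenol, C1 epimers | COC(c1ccc(O)cc1)[C@H](C)[C@@H](C)Cc1ccc(O)cc1
F6 | step 9 | 4-[(2R,3S)-4-(4-hydroxyphenyl)-2,3-dimethylbutylidene]cyclohexa-2,5-dien-1-one | O=C1C=CC(=C[C@H](C)[C@@H](C)Cc2ccc(O)cc2)C=C1
F7 | step 9 | 4,4′-[(1S,2R,3S)-2,3-dimethyl-1-(2,4,6-trimethoxyphenyl)butane-1,4-diyl]diphenol | COc1cc(OC)c([C@H](c2ccc(O)cc2)[C@H](C)[C@@H](C)Cc2ccc(O)cc2)c(OC)c1
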